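## Retrosynthetic overview

1. The succinimide is closed last, by neutral nitrile hydration and N‑acyl transfer on a syn‑aldol adduct (C12–C13). The C6 ketone and C12 aldehyde come from one double oxidation, and C8=CH2 comes from an 8‑ketone.
2. Key disconnection: C4–C5 and C9–C10 are cut together. Rings A and B form in one operation from an acyclic 2,3,4‑trichloride by Ag(I) ionisation to a chloriranium, followed by a cation–olefin bicyclisation ended by an enol silane.
3. The trans‑diequatorial 2α,3β‑dichloride is therefore made on the open chain, where it is simply a syn‑dichloride. It then controls C5, C9 and C10, so no decalin is ever chlorinated.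
4. Chain assembly: Paterson aldol (C6–C7), vinylogous Mukaiyama aldol (C1–C2) with SN2 chloride inversion, and catalytic enantioselective dichlorination of prenol (C3/C4).
5. Ring order: A then B within the step 10 cascade, then the imide in step 16.

Assumption: labdane numbering (C1–C20) is used for locants. The antipodes of the Ti ligand (step 1) and of Ipc2BCl (step 7) are taken to be those that give the drawn configurations.

## Forward route

**Step 1**
Reactants: 1, prenol (3‑methylbut‑2‑en‑1‑ol)
Product: 2, (S)‑2,3‑dichloro‑3‑methylbutan‑1‑ol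
Conditions: t‑BuOCl, ClTi(Oi‑Pr)3, chiral tridentate Schiff‑base amino‑alcohol ligand (15 mol %), hexanes, −20 °C
Reagents that add atoms: tert‑butyl hypochlorite CC(C)(C)OCl; chlorotitanium triisopropoxide CC(C)O[Ti](Cl)(OC(C)C)OC(C)C
Why: In this Ti(IV)/Schiff‑base‑catalysed enantioselective dichlorination of an allylic alcohol, the Ti‑bound alkoxide directs a ligand‑controlled anti chloronium/chloride addition that fixes the future C3 as S (about 90% ee, upgraded later by diastereomer separations).

**Step 2**
Reactants: 2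
Product: 3, (S)‑2,3‑dichloro‑3‑methylbutanal
Conditions: DMP, CH2Cl2, 0 °C → rt, no amine; used crude
Reagents that add atoms: none
Why: Dess–Martin oxidation is non‑basic, so the α‑chloro centre is not racemised and the β‑tertiary chloride is not lost by E1cB.

**Step 3**
Reactants: 4, prenal (3‑methylbut‑2‑enal)
Product: 5, (E)‑1‑(tert‑butyldimethylsilyloxy)‑3‑methylbuta‑1,3‑diene
Conditions: TBSOTf, Et3N, Et2O, 0 °C → rt
Reagents that add atoms: TBSOTf CC(C)(C)[Si](C)(C)OS(=O)(=O)C(F)(F)F
Why: Soft γ‑enolisation of the O‑silylated enal forms the silyl dienol ether, and no stereocentre is created.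

**Step 4**
Reactants: 3 and 5
Product: 6, (2E,5S,6S)‑6,7‑dichloro‑5‑hydroxy‑3,7‑dimethyloct‑2‑enal
Conditions: BF3·OEt2, CH2Cl2/Et2O 9:1, −78 °C; aq NaHCO3
Reagents that add atoms: none beyond the numbered reactants (TBS is lost)
Why: In this vinylogous Mukaiyama aldol, γ‑attack through an open transition state under Cornforth/polar Felkin–Anh control by the α‑Cl gives the 1,2‑anti chlorohydrin (new C2 = S), while the s‑trans diene gives the E C5=C10 alkene.

**Step 5**
Reactants: 6
Product: 7, (2E,5R,6S)‑5,6,7‑trichloro‑3,7‑dimethyloct‑2‑enal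
Conditions: PPh3, NCS, CH2Cl2, 0 °C → rt
Reagents that add atoms: N‑chlorosuccinimide O=C1CCC(=O)N1Cl
Why: In this Appel‑type deoxychlorination, SN2 attack of chloride on the alkoxyphosphonium inverts C2 and turns the anti chlorohydrin into the syn‑2,3‑dichloride (the future 2α,3β), and the flanking C–Cl dipoles disfavour ionisation.

**Step 6**
Reactants: 8, (tert‑butyldimethylsilyloxy)acetaldehyde; 9, 1‑(triphenylphosphoranylidene)propan‑2‑one
Product: 10, (E)‑5‑(tert‑butyldimethylsilyloxy)pent‑3‑en‑2‑one
Conditions: CH2Cl2, rt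
Reagents that add atoms: none beyond the numbered reactants
Why: Wittig olefination with a stabilised ylide gives the E‑enone, which carries C7, C8, C9, C11 and C12.

**Step 7**
Reactants: 10 and 7
Product: 11, (2E,7E,6S,10R,11S)‑1‑(TBSO)‑10,11,12‑trichloro‑6‑hydroxy‑8,12‑dimethyltrideca‑2,7‑dien‑4‑one
Conditions: (+)‑Ipc2BCl, Et3N, Et2O, 0 °C; then 7, −78 → −20 °C; pH 7 buffer, H2O2, MeOH, 0 °C
Reagents that add atoms: none beyond the numbered reactants
Why: In this Paterson boron aldol of a methyl ketone, reagent‑controlled Si‑face attack on the enal sets labdane C6 as S (about 5:1, separable); this centre is sacrificial, needed only to sit equatorial in step 10 before it is oxidised in step 13.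

**Step 8**
Reactants: 11
Product: 12, the 6‑O‑TBS ether of 11
Conditions: TBSOTf, 2,6‑lutidine, CH2Cl2, −78 °C
Reagents that add atoms: TBSOTf CC(C)(C)[Si](C)(C)OS(=O)(=O)C(F)(F)F
Why: Silylation blocks dehydration and retro‑aldol, and the silyl ether cannot participate at a C10 cation as an ester would.

**Step 9**
Reactants: 12
Product: 13, (3Z,7E,6S,10R,11S)‑1,6‑bis(TBSO)‑10,11,12‑trichloro‑8,12‑dimethyl‑4‑(triethylsilyloxy)trideca‑3,7‑diene
Conditions: Et3SiH, RhCl(PPh3)3 (2 mol %), THF, 50 °C
Reagents that add atoms: triethylsilane CC[SiH](CC)CC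
Why: Rh‑catalysed 1,4‑hydrosilylation (Ojima type) touches only the enone and gives the C8=C9 (Z)‑enol silane regiospecifically under neutral conditions, so there is no β‑elimination of the C6 silyloxy group.

**Step 10 (key step)**
Reactants: 13
Product: 14, 2α,3β‑dichloro‑6α,12‑bis(TBSO)‑13,14,15,16,17‑pentanorlabdan‑8‑one (trans‑decalone; 5α‑H, 9α‑H, 10β‑Me)
Conditions: AgOTf (1.5 equiv), 2,6‑di‑tert‑butyl‑4‑methylpyridine, 4 Å MS, CH2Cl2, −78 → −20 °C; Et3N/MeOH quench
Reagents that add atoms: none
Why: Proposed new method: Ag(I) abstracts only the tertiary chloride and the C3 chlorine bridges to a configurationally stable chloriranium/β‑chloro cation; the E C5=C10 alkene attacks C4 through a chair with 2‑Cl, 3‑Cl and 6‑OTBS all equatorial, and the C10 cation is trapped anti by the (Z)‑enol silane through a second chair (Stork–Eschenmoser), which sets 5α‑H, 10β‑Me and the equatorial C9 chain at once (C9 can also be corrected by equilibration α to the ketone); the closest known reaction types are stereospecific haliranium polyene cyclisations launched by solvolysis of enantioenriched vicinal dihalides, Lewis‑acid tert‑alkylation of silyl enol ethers with tert‑alkyl chlorides, and enol‑silane‑terminated cation–olefin bicyclisations.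

**Step 11**
Reactants: 14
Product: 15, 2α,3β‑dichloro‑6α,12‑bis(TBSO)‑13,14,15,16‑tetranorlabd‑8(17)‑ene
Conditions: Cp2TiMe2, toluene, 70 °C, dark
Reagents that add atoms: dimethyltitanocene [CH3-].[CH3-].[Ti+4].c1cc[cH-]c1.c1cc[cH-]c1
Why: Petasis methylenation is non‑basic, so it causes no C9 epimerisation and no β‑elimination of 6‑OTBS, and it avoids Zn‑based reagents that could reduce the vicinal dichloride.

**Step 12**
Reactants: 15
Product: 16, 2α,3β‑dichloro‑13,14,15,16‑tetranorlabd‑8(17)‑ene‑6α,12‑diol
Conditions: 48% aq HF, MeCN, 0 °C → rt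
Reagents that add atoms: none
Why: Global fluoride desilylation removes both TBS groups, and the chlorides and alkene are inert to it.

**Step 13**
Reactants: 16
Product: 17, 2α,3β‑dichloro‑6‑oxo‑13,14,15,16‑tetranorlabd‑8(17)‑en‑12‑al
Conditions: DMP (3 equiv), NaHCO3, CH2Cl2, 0 °C → rt; used directly
Reagents that add atoms: none
Why: A buffered double Dess–Martin oxidation unveils the C12 aldehyde and the C6 ketone together, and neutral oxidation of 6α‑hydroxy‑8(17)‑enes gives the unconjugated β,γ‑enone.

**Step 14**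
Reactants: 18, (R)‑4‑benzyloxazolidin‑2‑one; 19, 3‑cyanopropanoic acid
Product: 20, (R)‑4‑benzyl‑3‑(3‑cyanopropanoyl)oxazolidin‑2‑one
Conditions: PivCl, Et3N, THF, −20 °C; then 18, LiCl, rt
Reagents that add atoms: none beyond the numbered reactants
Why: This is a mixed‑anhydride N‑acylation of the Evans auxiliary.

**Step 15**
Reactants: 20 and 17
Product: 21, (R)‑4‑benzyl‑3‑[(2R,3S)‑2‑(cyanomethyl)‑3‑hydroxy‑4‑(decalinyl)butanoyl]oxazolidin‑2‑one, i.e. (12S,13R), with the decalinyl group attached through C9
Conditions: 20 (1.3 equiv), Bu2BOTf, i‑Pr2NEt, CH2Cl2, −78 → 0 °C; then 17, −78 → −30 °C; pH 7 buffer, MeOH, H2O2, 0 °C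
Reagents that add atoms: none beyond the numbered reactants
Why: In this Evans syn aldol, the Z‑boron enolate in a Zimmerman–Traxler chair under the (R)‑auxiliary gives 12S,13R, the aldehyde reacts far faster than the hindered C6 ketone, and the low temperature with little free base spares the β,γ‑enone.

**Step 16**
Reactants: 21
Product: 22, haterumaimide B
Conditions: [PtH(PMe2OH)(PMe2O)2H] (5 mol %), EtOH/H2O 4:1, 70 °C
Reagents that add atoms: water O
Why: Ghaffar–Parkins nitrile hydration is neutral, and the resulting primary amide closes 5‑exo‑trig onto the activated N‑acyl carbonyl (N‑acyl transfer) and expels the oxazolidinone, so the imide forms without base and neither C13 nor the β,γ‑enone is disturbed.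

## Compound list

| No. | Name | SMILES | Role |
|---|---|---|---|
| 1 | prenol | CC(C)=CCO | starting material |
| 2 | (S)‑2,3‑dichloro‑3‑methylbutan‑1‑ol | CC(C)(Cl)[C@@H](Cl)CO | intermediate |
| 3 | (S)‑2,3‑dichloro‑3‑methylbutanal | CC(C)(Cl)[C@@H](Cl)C=O | intermediate |
| 4 | prenal | CC(C)=CC=O | starting material |
| 5 | (E)‑1‑(TBSO)‑3‑methylbuta‑1,3‑diene | C=C(C)/C=C/O[Si](C)(C)C(C)(C)C | intermediate |
| 6 | (2E,5S,6S)‑6,7‑dichloro‑5‑hydroxy‑3,7‑dimethyloct‑2‑enal | CC(C)(Cl)[C@@H](Cl)[C@@H](O)C/C(C)=C/C=O | intermediate |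
| 7 | (2E,5R,6S)‑5,6,7‑trichloro‑3,7‑dimethyloct‑2‑enal | CC(C)(Cl)[C@@H](Cl)[C@H](Cl)C/C(C)=C/C=O | intermediate |
| 8 | (TBSO)acetaldehyde | O=CCO[Si](C)(C)C(C)(C)C | starting material |
| 9 | 1‑(triphenylphosphoranylidene)propan‑2‑one | CC(=O)C=P(c1ccccc1)(c1ccccc1)c1ccccc1 | starting material |
| 10 | (E)‑5‑(TBSO)pent‑3‑en‑2‑one | CC(=O)/C=C/CO[Si](C)(C)C(C)(C)C | intermediate |
| 11 | aldol adduct (6S,10R,11S) | CC(C)(Cl)[C@@H](Cl)[C@H](Cl)C/C(C)=C/[C@@H](O)CC(=O)/C=C/CO[Si](C)(C)C(C)(C)C | intermediate |
| 12 | 6‑O‑TBS ether of 11 | CC(C)(Cl)[C@@H](Cl)[C@H](Cl)C/C(C)=C/[C@@H](O[Si](C)(C)C(C)(C)C)CC(=O)/C=C/CO[Si](C)(C)C(C)(C)C | intermediate |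
| 13 | (Z)‑TES enol ether, the cyclisation substrate | CC(C)(Cl)[C@@H](Cl)[C@H](Cl)C/C(C)=C/[C@@H](O[Si](C)(C)C(C)(C)C)C/C(O[Si](CC)(CC)CC)=C/CCO[Si](C)(C)C(C)(C)C | intermediate |
| 14 | 2α,3β‑dichloro‑6α,12‑bis(TBSO)‑pentanorlabdan‑8‑one | O=C1C[C@H](O[Si](C)(C)C(C)(C)C)[C@H]2C(C)(C)[C@@H](Cl)[C@H](Cl)C[C@]2(C)[C@H]1CCO[Si](C)(C)C(C)(C)C | intermediate |
| 15 | 8(17)‑methylene bis‑TBS ether | C=C1C[C@H](O[Si](C)(C)C(C)(C)C)[C@H]2C(C)(C)[C@@H](Cl)[C@H](Cl)C[C@]2(C)[C@H]1CCO[Si](C)(C)C(C)(C)C | intermediate |
| 16 | 6α,12‑diol | C=C1C[C@H](O)[C@H]2C(C)(C)[C@@H](Cl)[C@H](Cl)C[C@]2(C)[C@H]1CCO | intermediate |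
| 17 | 6‑oxo‑12‑al | C=C1CC(=O)[C@H]2C(C)(C)[C@@H](Cl)[C@H](Cl)C[C@]2(C)[C@H]1CC=O | intermediate |
| 18 | (R)‑4‑benzyloxazolidin‑2‑one | O=C1N[C@H](Cc2ccccc2)CO1 | starting material |
| 19 | 3‑cyanopropanoic acid | N#CCCC(=O)O | starting material |
| 20 | (R)‑4‑benzyl‑3‑(3‑cyanopropanoyl)oxazolidin‑2‑one | N#CCCC(=O)N1[C@H](Cc2ccccc2)COC1=O | intermediate |
| 21 | Evans syn‑aldol adduct (12S,13R) | C=C1CC(=O)[C@H]2C(C)(C)[C@@H](Cl)[C@H](Cl)C[C@]2(C)[C@H]1C[C@H](O)[C@@H](CC#N)C(=O)N1[C@H](Cc2ccccc2)COC1=O | intermediate |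
| 22 | haterumaimide B (2R,3R,5R,9S,10R,12S,13R) | C=C1CC(=O)[C@H]2C(C)(C)[C@@H](Cl)[C@H](Cl)C[C@]2(C)[C@H]1C[C@H](O)[C@H]1CC(=O)NC1=O | target |

## Step count

- Total steps: 16.
- Longest linear sequence: 13 steps (1→2→3→6→7→11→12→13→14→15→16→17→21→22).

## Steps most likely to fail, with fallbacks

1. **Step 10.** The doubly deactivated tertiary chloride may ionise slowly, and E1 loss of a proton or attack on the allylic silyl ether could compete.
   Fallback: abandon cationic C4–C5 bond formation.
   - Buy the C4–C5 bond in 3,3‑dimethylglutaric anhydride.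
   - Set C3 by organocatalytic aldehyde α‑chlorination and C2 by the same vinylogous aldol and inversion.
   - Close rings A and B by an intramolecular Diels–Alder/double Michael reaction of a C5=C6(OSi)–C7=C8 silyloxydiene onto the C9=C10 enoate, which is polarity‑matched and involves no carbocation.
2. **Step 5.** Participation by the C3 chlorine would give retention and hence the anti‑dichloride, and vinylogous elimination is also possible.
   Fallback: avoid the SN2 step altogether.
   - Ti‑catalysed enantioselective anti‑dichlorination of (Z)‑4‑methylpenta‑2,4‑dien‑1‑ol gives the syn‑2,3‑dichloride in one stereospecific step.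
   - Join the C1 triflate to an (E)‑alkenyl cuprate carrying C10=C5–C6 as an acetal.
   - Add HCl to the isopropenyl group to regain 7.
3. **Step 16**, together with handling of the β,γ‑enone from step 13 onward. The imide may fail to close, or the enone may slip into conjugation on heating.
   Fallback: build the imide before the ketone exists.
   - Selectively deprotect C12 in 15 and oxidise it to the aldehyde.
   - Run the aldol with the methyl succinate imide and form the succinimide with NH3 while 6α‑OTBS is still in place.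
   - Mask C12‑OH as a Troc carbonate, remove the TBS group with HF and oxidise C6 with DMP.
   - Release C12‑OH with Zn/AcOH as the last step.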